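**Plan**
With the ring numbered C1 (CO2H), C2 (OH), C3, C4 (OMe), C5, C6 (2-oxotridecyl), the retrosynthesis first cuts the C1–CO2H bond and masks the side-chain ketone as a dioxolane. This leaves ring atoms C2–C6 as a 5-alkyl-3-methoxyphenol: one free and one methylated oxygen, meta to each other, with the carbon chain on the third alternate carbon.
That pattern is what a vinylketene and methoxyacetylene assemble, so the benzene ring is cut next at C2–C3 and C4–C5 (and reopened at C1–C2), back to a 3-substituted cyclobutenone and methoxyacetylene.
The cyclobutenone is cut across its four-membered ring to dichloroketene and a terminal alkyne, and the alkyne is traced to methyl 3-oxotetradecanoate by one-carbon homologation at the ester carbon.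
Forward: the C15 chain is completed first, the four-membered ring follows, the benzene ring (the only ring of the target) is closed in the benzannulation, the carboxyl carbon is added at C1 by ortho-formylation and oxidation, and the ketone is released last.
The target has no stereocentre, so no stereocontrol is needed; the control problems are regiochemical (orientation of the ketene–alkyne addition, site of formylation).

Key step: step 7

Assumption: the target is taken as the open-chain keto acid as drawn; its ring–chain tautomer (the 3-hydroxy-3,4-dihydroisocoumarin lactol) is regarded as the same substance.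

**Route**

Step 1
Reactants: 1 methyl 3-oxotetradecanoate
Product: 2 methyl 2-(2-undecyl-1,3-dioxolan-2-yl)acetate
Conditions: HOCH2CH2OH (3 equiv), p-TsOH·H2O (cat.), PhH, reflux, Dean–Stark
Reagents that add atoms: ethylene glycol, OCCO
Why: Acid-catalysed ketalisation with azeotropic removal of water is routine for β-keto esters and masks the ketone and its acidic methylene for the reductive, basic and thermal steps that follow.

Step 2
Reactants: 2 methyl 2-(2-undecyl-1,3-dioxolan-2-yl)acetate
Product: 4 2-(2-undecyl-1,3-dioxolan-2-yl)acetaldehyde, via aluminium hemiacetal 3 (not isolated)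
Conditions: iBu2AlH (1.1 equiv), CH2Cl2, −78 °C; then MeOH, aq. potassium sodium tartrate (KNaC4H4O6), −78 °C → rt
Reagents that add atoms: none
Why: Partial ester reduction with iBu2AlH should stop at the tetrahedral aluminium hemiacetal 3, which persists at −78 °C (helped by chelation to a dioxolane oxygen) and releases the aldehyde only on aqueous work-up.

Step 3
Reactants: 4 2-(2-undecyl-1,3-dioxolan-2-yl)acetaldehyde
Product: 5 2-(prop-2-yn-1-yl)-2-undecyl-1,3-dioxolane
Conditions: dimethyl (1-diazo-2-oxopropyl)phosphonate (1.3 equiv), K2CO3 (2 equiv), MeOH, 0 °C → rt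
Reagents that add atoms: dimethyl (1-diazo-2-oxopropyl)phosphonate (Ohira–Bestmann reagent), CC(=O)C(=[N+]=[N-])P(=O)(OC)OC
Why: The Seyferth–Gilbert homologation in its Ohira–Bestmann form turns enolisable aldehydes into terminal alkynes under mild carbonate conditions to which the ketal is inert.

Step 4
Reactants: 5 2-(prop-2-yn-1-yl)-2-undecyl-1,3-dioxolane; 6 trichloroacetyl chloride
Product: 7 4,4-dichloro-3-[(2-undecyl-1,3-dioxolan-2-yl)methyl]cyclobut-2-en-1-one
Conditions: Zn–Cu couple, Et2O–MeOCH2CH2OMe, rt, slow addition of 6
Reagents that add atoms: none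
Why: Dichloroketene, released from 6 by zinc, undergoes the established [2+2] cycloaddition with terminal alkynes, its carbonyl carbon bonding to the terminal alkyne carbon so that the side chain sits at C3, while 1,2-dimethoxyethane ties up ZnCl2 and so shields the ketal.

Step 5
Reactants: 7 4,4-dichloro-3-[(2-undecyl-1,3-dioxolan-2-yl)methyl]cyclobut-2-en-1-one
Product: 8 3-[(2-undecyl-1,3-dioxolan-2-yl)methyl]cyclobut-2-en-1-one
Conditions: Zn dust, AcOH, TMEDA, EtOH, 0 °C → rt
Reagents that add atoms: none
Why: Zinc reduction of α,α-dichlorocyclobutenones in amine-buffered acetic acid is the standard second half of the dichloroketene route to 3-substituted cyclobutenones, and the buffered medium is too mild to hydrolyse the dioxolane.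

Step 6
Reactants: 9 chloroacetaldehyde dimethyl acetal (2-chloro-1,1-dimethoxyethane)
Product: 11 methoxyacetylene, via sodium methoxyacetylide 10 (not isolated)
Conditions: NaNH2 (3.3 equiv), liq. NH3, −33 °C; NH3 evaporated; then cold satd aq. NaCl, −70 °C → warm bath, distilled into a −78 °C trap
Reagents that add atoms: none
Why: Twofold base-induced elimination (methanol and hydrogen chloride) from the chloroacetal with excess NaNH2 is the classical preparation of this alkyne; it arrives as its sodium acetylide, is protonated by water, and the volatile product is used at once as a cold toluene solution.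

Step 7
Reactants: 8 3-[(2-undecyl-1,3-dioxolan-2-yl)methyl]cyclobut-2-en-1-one; 11 methoxyacetylene
Product: 16 3-methoxy-5-[(2-undecyl-1,3-dioxolan-2-yl)methyl]phenol, via vinylketene 12 (not isolated), via 4-vinylcyclobutenone 13 (not isolated), via dienylketene 14 (not isolated), via cyclohexadienone 15 (not isolated)
Conditions: 11 (2 equiv), PhMe, 80 °C, sealed tube
Reagents that add atoms: none
Why: At 80 °C the cyclobutenone opens by a reversible 4-electron electrocyclic cleavage to vinylketene 12, whose ketene C=C adds across methoxyacetylene in a [2+2] cycloaddition to give 4-vinylcyclobutenone 13; a second 4-electron opening gives dienylketene 14, which undergoes 6-electron electrocyclisation to cyclohexadienone 15, and tautomerisation delivers phenol 16. This is the Danheiser benzannulation of a cyclobutenone with an alkoxyacetylene, the substrate pairing for which the reaction is best established. The benzene ring is closed by the disrotatory 6-electron electrocyclisation that joins the ketene carbon (future C2) to the terminal methylene carbon (future C1), after the intermolecular cycloaddition has made the C2–C3 and C4–C5 bonds. No stereocentre is set, because the single sp3 centres of 13 and 15 are erased on ring opening and aromatisation. The one selectivity required is the orientation of the ketene–alkyne addition, and polarity fixes it: the electrophilic ketene carbonyl carbon bonds to the nucleophilic unsubstituted carbon of methoxyacetylene, so the free hydroxyl (from the ketene oxygen) and the methoxy group end up meta, with the side chain on the third alternate carbon. Because the opening of 13 is reversible, only the dienylketene geometry able to cyclise is drained off, and the neutral thermal conditions leave the dioxolane untouched.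

Step 8
Reactants: 16 3-methoxy-5-[(2-undecyl-1,3-dioxolan-2-yl)methyl]phenol
Product: 18 2-hydroxy-4-methoxy-6-[(2-undecyl-1,3-dioxolan-2-yl)methyl]benzaldehyde, via hydroxymethylphenol 17 (not isolated)
Conditions: MgCl2 (anhydrous, 2 equiv), Et3N (4 equiv), (CH2O)n (6 equiv), MeCN, reflux; then cold 5% aq. citric acid
Reagents that add atoms: paraformaldehyde (as formaldehyde), C=O
Why: In the magnesium-mediated Casiraghi–Skattebøl ortho-formylation the chloromagnesium phenoxide delivers coordinated formaldehyde only to a carbon ortho to oxygen; of the two such carbons the one para to the methoxy group should be the more nucleophilic (as in formylations of orcinol-type ethers, which avoid the carbon between the two oxygens), and the hydroxymethyl intermediate 17 is oxidised in the flask by hydride transfer to a second formaldehyde.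

Step 9
Reactants: 18 2-hydroxy-4-methoxy-6-[(2-undecyl-1,3-dioxolan-2-yl)methyl]benzaldehyde
Product: 19 2-hydroxy-4-methoxy-6-[(2-undecyl-1,3-dioxolan-2-yl)methyl]benzoic acid
Conditions: NaClO2, NaH2PO4, 2-methyl-2-butene (excess), t-BuOH/H2O, 0 °C → rt
Reagents that add atoms: sodium chlorite, [Na+].[O-]Cl=O
Why: The Lindgren–Pinnick chlorite oxidation converts hindered, electron-rich salicylaldehydes into salicylic acids without attacking the free phenol as long as the alkene traps hypochlorous acid, and the phosphate buffer is mild toward the ketal, which is kept until now so that the ketone cannot condense with the ortho aldehyde.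

Step 10
Reactants: 19 2-hydroxy-4-methoxy-6-[(2-undecyl-1,3-dioxolan-2-yl)methyl]benzoic acid
Product: 20 2-hydroxy-4-methoxy-6-(2-oxotridecyl)benzoic acid (target)
Conditions: 1 M aq. HCl, THF, rt
Reagents that add atoms: water, O
Why: Acid-catalysed hydrolysis of a dialkyl-ketone dioxolane proceeds at room temperature, where the electron-rich salicylic acid should not decarboxylate and the aqueous medium disfavours dehydration of the keto acid to the isocoumarin.

**Compound list**
1 | methyl 3-oxotetradecanoate | CCCCCCCCCCCC(=O)CC(=O)OC | starting material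
2 | methyl 2-(2-undecyl-1,3-dioxolan-2-yl)acetate | CCCCCCCCCCCC1(CC(=O)OC)OCCO1 | intermediate
3 | [1-methoxy-2-(2-undecyl-1,3-dioxolan-2-yl)ethoxy]bis(2-methylpropyl)aluminium (aluminium hemiacetal) | CCCCCCCCCCCC1(CC(OC)O[Al](CC(C)C)CC(C)C)OCCO1 | intermediate (not isolated)
4 | 2-(2-undecyl-1,3-dioxolan-2-yl)acetaldehyde | CCCCCCCCCCCC1(CC=O)OCCO1 | intermediate
5 | 2-(prop-2-yn-1-yl)-2-undecyl-1,3-dioxolane | CCCCCCCCCCCC1(CC#C)OCCO1 | intermediate
6 | trichloroacetyl chloride | ClC(Cl)(Cl)C(Cl)=O | starting material
7 | 4,4-dichloro-3-[(2-undecyl-1,3-dioxolan-2-yl)methyl]cyclobut-2-en-1-one | CCCCCCCCCCCC1(CC2=CC(=O)C2(Cl)Cl)OCCO1 | intermediate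
8 | 3-[(2-undecyl-1,3-dioxolan-2-yl)methyl]cyclobut-2-en-1-one | CCCCCCCCCCCC1(CC2=CC(=O)C2)OCCO1 | intermediate
9 | chloroacetaldehyde dimethyl acetal (2-chloro-1,1-dimethoxyethane) | COC(CCl)OC | starting material
10 | sodium methoxyacetylide | [Na+].[C-]#COC | intermediate (not isolated)
11 | methoxyacetylene | COC#C | intermediate
12 | 3-[(2-undecyl-1,3-dioxolan-2-yl)methyl]buta-1,3-dien-1-one (vinylketene) | CCCCCCCCCCCC1(CC(=C)C=C=O)OCCO1 | intermediate (not isolated)
13 | 3-methoxy-4-[3-(2-undecyl-1,3-dioxolan-2-yl)prop-1-en-2-yl]cyclobut-2-en-1-one (racemic 4-vinylcyclobutenone) | CCCCCCCCCCCC1(CC(=C)C2C(=O)C=C2OC)OCCO1 | intermediate (not isolated)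
14 | (3E)-3-methoxy-5-[(2-undecyl-1,3-dioxolan-2-yl)methyl]hexa-1,3,5-trien-1-one (dienylketene, C2 and C5 cis on the central double bond) | CCCCCCCCCCCC1(CC(=C)/C=C(OC)\C=C=O)OCCO1 | intermediate (not isolated)
15 | 3-methoxy-5-[(2-undecyl-1,3-dioxolan-2-yl)methyl]cyclohexa-2,4-dien-1-one | CCCCCCCCCCCC1(CC2=CC(OC)=CC(=O)C2)OCCO1 | intermediate (not isolated)
16 | 3-methoxy-5-[(2-undecyl-1,3-dioxolan-2-yl)methyl]phenol | CCCCCCCCCCCC1(Cc2cc(O)cc(OC)c2)OCCO1 | intermediate
17 | 2-(hydroxymethyl)-5-methoxy-3-[(2-undecyl-1,3-dioxolan-2-yl)methyl]phenol | CCCCCCCCCCCC1(Cc2cc(OC)cc(O)c2CO)OCCO1 | intermediate (not isolated)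
18 | 2-hydroxy-4-methoxy-6-[(2-undecyl-1,3-dioxolan-2-yl)methyl]benzaldehyde | CCCCCCCCCCCC1(Cc2cc(OC)cc(O)c2C=O)OCCO1 | intermediate
19 | 2-hydroxy-4-methoxy-6-[(2-undecyl-1,3-dioxolan-2-yl)methyl]benzoic acid | CCCCCCCCCCCC1(Cc2cc(OC)cc(O)c2C(=O)O)OCCO1 | intermediate
20 | 2-hydroxy-4-methoxy-6-(2-oxotridecyl)benzoic acid | CCCCCCCCCCCC(=O)Cc1cc(OC)cc(O)c1C(=O)O | target

**Count**
Total steps: 10. Longest linear sequence: 9 steps (steps 1–5 and 7–10, from methyl 3-oxotetradecanoate); methoxyacetylene is made in one step on a side branch.

**Steps most likely to fail**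

Step 8. The risk is poor site selectivity between the two carbons ortho to the phenoxide: the desired C1 is flanked by the ketal-bearing methylene, so attack at the carbon between the two oxygens may compete. The fallback sets out from 16 and replaces chelation-directed formylation by a halogenation directed by the methoxy group. Acetylation (Ac2O, pyridine) gives 3-methoxy-5-[(2-undecyl-1,3-dioxolan-2-yl)methyl]phenyl acetate F1, in which the methoxy group is the only strong donor. NBS in MeCN should then brominate para to it, giving 2-bromo-5-methoxy-3-[(2-undecyl-1,3-dioxolan-2-yl)methyl]phenyl acetate F2. K2CO3 in MeOH frees 2-bromo-5-methoxy-3-[(2-undecyl-1,3-dioxolan-2-yl)methyl]phenol F3. Treatment with n-BuLi (2.2 equiv, THF, −78 °C) forms the lithiated phenoxide by bromine–lithium exchange, and CO2 carboxylates it. The fallback rejoins the route at 19, bypassing 18 and step 9.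

Step 4. The risk is Lewis-acid opening of the dioxolane by ZnCl2 and the acid chloride, or oligomerisation of dichloroketene outrunning its addition to an unactivated alkyne. The fallback sets out from 5 and builds the four-membered ring by a keteniminium [2+2] cycloaddition instead. N,N-Dimethylacetamide, Tf2O and 2,4,6-collidine in ClCH2CH2Cl (reflux) generate the keteniminium salt, which should add to the alkyne to give N,N-dimethyl-3-[(2-undecyl-1,3-dioxolan-2-yl)methyl]cyclobut-2-en-1-iminium trifluoromethanesulfonate F4. Hydrolysis with aq. NaHCO3 gives the cyclobutenone directly, so the fallback rejoins the route at 8 and bypasses 7 and step 5, with no zinc halide present at any point.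

Step 10. The risk is acid-promoted cyclodehydration of the liberated keto acid (through its lactol) during ketal cleavage, so that the open form is not obtained cleanly. The fallback sets out from 19 and takes the cyclisation deliberately to completion. p-TsOH·H2O in wet acetone, followed by PhMe at reflux, should give 8-hydroxy-6-methoxy-3-undecyl-1H-isochromen-1-one F5. The enol lactone is then opened with aq. KOH in EtOH at rt, and cold acidification to pH 3 at 0 °C releases the keto acid, returning to the route at 20.

Further compounds
F1 | step 8 | 3-methoxy-5-[(2-undecyl-1,3-dioxolan-2-yl)methyl]phenyl acetate | CCCCCCCCCCCC1(Cc2cc(OC)cc(OC(C)=O)c2)OCCO1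
F2 | step 8 | 2-bromo-5-methoxy-3-[(2-undecyl-1,3-dioxolan-2-yl)methyl]phenyl acetate | CCCCCCCCCCCC1(Cc2cc(OC)cc(OC(C)=O)c2Br)OCCO1
F3 | step 8 | 2-bromo-5-methoxy-3-[(2-undecyl-1,3-dioxolan-2-yl)methyl]phenol | CCCCCCCCCCCC1(Cc2cc(OC)cc(O)c2Br)OCCO1
F4 | step 4 | N,N-dimethyl-3-[(2-undecyl-1,3-dioxolan-2-yl)methyl]cyclobut-2-en-1-iminium trifluoromethanesulfonate | C[N+](C)=C1C=C(CC2(CCCCCCCCCCC)OCCO2)C1.[O-]S(=O)(=O)C(F)(F)F
F5 | step 10 | 8-hydroxy-6-methoxy-3-undecyl-1H-isochromen-1-one | CCCCCCCCCCCc1cc2cc(OC)cc(O)c2c(=O)o1
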